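**Retrosynthetic overview**

- The target is epicatechin-(4β→6)-epigallocatechin 3,3'-di-O-gallate. Global hydrogenolysis and galloylation of the only two free hydroxyls (lower 3-OH and 3'-OH) lead back to a benzyl-protected dimer.
- Ring C of the lower unit is opened at C4–C4a. This gives an aryl ether whose C2 carries ring B and whose C3–C4 is a terminal oxirane; the ring is closed by a 6-endo Friedel–Crafts epoxy–arene alkylation.
- Enabling feature: ring A of the lower unit is a phloroglucinol ring, and C6 (which carries the upper unit) lies para to C8a–O1. In the open precursor C4a and C8 are therefore equivalent, each ortho to O1 and next to C5–O or C7–O, so closure at either carbon gives only the 4→6 isomer.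
- The O1–C2 ether comes from a Mitsunobu inversion between an epicatechin–phloroglucinol adduct (C4 cation of perbenzylated epicatechin plus phloroglucinol, three equivalent CH) and an erythro epoxy alcohol (from 3,4,5-trihydroxybenzaldehyde by vinyl addition and Sharpless kinetic resolution).
- Order of ring formation: upper rings A, C and B from the chiral pool; ketal ring on lower ring B; oxirane; lower ring C last.

Key step: step 11

Remark: the target is read as upper unit (2R,3R,4S) and lower unit (2R,3R); 3,4,5-tris(benzyloxy)benzoyl chloride is taken as a purchasable reagent.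

**Route**

Step 1
Reactants: 1 (−)-epicatechin
Product: 2 5,7,3',4'-tetra-O-benzyl-(−)-epicatechin
Conditions: BnBr (4.4 equiv), K2CO3, DMF, 0 °C → rt
Reagents that add atoms: benzyl bromide, BrCc1ccccc1
Why: Williamson ether synthesis in which carbonate deprotonates only the four phenols and not the secondary 3-OH, so the tetrabenzyl ether should form without touching C2 or C3.

Step 2
Reactants: 2 5,7,3',4'-tetra-O-benzyl-(−)-epicatechin
Product: 3 3,5,7,3',4'-penta-O-benzyl-(−)-epicatechin
Conditions: NaH, BnBr, DMF, 0 °C → rt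
Reagents that add atoms: benzyl bromide, BrCc1ccccc1
Why: Williamson ether synthesis on the secondary alkoxide, which caps the upper 3-OH with a group that cannot be galloylated in step 13 and that falls in the final hydrogenolysis.

Step 3
Reactants: 3 3,5,7,3',4'-penta-O-benzyl-(−)-epicatechin
Product: 4 (2R,3R,4S)-4-(2-ethoxyethoxy)-penta-O-benzylepicatechin
Conditions: DDQ (2 equiv), 2-ethoxyethanol, CH2Cl2, rt
Reagents that add atoms: 2-ethoxyethanol, CCOCCO
Why: DDQ-mediated oxidative benzylic C–H etherification, in which hydride abstraction from C4 (activated by the ortho and para benzyloxy groups of ring A) is followed at once by capture of the oxidised carbon by the alcohol on the β-face, anti to the 2-aryl and 3-benzyloxy groups (the C4 configuration is lost again in step 4).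

Step 4
Reactants: 4 (2R,3R,4S)-4-(2-ethoxyethoxy)-penta-O-benzylepicatechin, 5 phloroglucinol (10 equiv)
Product: 7 penta-O-benzylepicatechin-(4β→2)-phloroglucinol, via flavan-4-yl cation 6 (not isolated)
Conditions: BF3·OEt2, THF/CH2Cl2, −40 → 0 °C
Reagents that add atoms: none
Why: Lewis-acid-promoted Friedel–Crafts flavanylation (the usual interflavan-bond-forming reaction), in which BF3 ionises the C4 ether to cation 6, the three ring CH of phloroglucinol are equivalent so only one constitution can form, attack anti to the α-oriented 2-aryl and 3-benzyloxy groups sets the 3,4-trans (4β, 4S) center, and the excess of 5 suppresses double flavanylation.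

Step 5
Reactants: 8 3,4,5-trihydroxybenzaldehyde
Product: 9 7-hydroxy-2,2-diphenyl-1,3-benzodioxole-5-carbaldehyde
Conditions: Ph2CCl2, Ph2O, 170 °C
Reagents that add atoms: dichlorodiphenylmethane, ClC(Cl)(c1ccccc1)c1ccccc1
Why: Catechol ketalisation, in which a five-membered ketal can only bridge two adjacent hydroxyls and the two adjacent pairs of 8 are equivalent, so exactly one phenol (the future 3'-OH) should stay free.

Step 6
Reactants: 9 7-hydroxy-2,2-diphenyl-1,3-benzodioxole-5-carbaldehyde
Product: 10 2,2-diphenyl-7-(triisopropylsilyloxy)-1,3-benzodioxole-5-carbaldehyde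
Conditions: TIPSCl, imidazole, DMF, rt
Reagents that add atoms: chlorotriisopropylsilane, CC(C)[Si](Cl)(C(C)C)C(C)C
Why: Silylation of the phenol, with the TIPS ether chosen because it should survive the Grignard reagent, carbonate base and the Lewis acid of step 11 and still leave with fluoride in the presence of benzyl ethers.

Step 7
Reactants: 10 2,2-diphenyl-7-(triisopropylsilyloxy)-1,3-benzodioxole-5-carbaldehyde
Product: 11 rac-1-[2,2-diphenyl-7-(triisopropylsilyloxy)-1,3-benzodioxol-5-yl]prop-2-en-1-ol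
Conditions: CH2=CHMgBr, THF, −78 → 0 °C; then aq. NH4Cl
Reagents that add atoms: vinylmagnesium bromide, C=C[Mg]Br
Why: Grignard 1,2-addition to the aldehyde, which forms the carbinol center as a racemate that is resolved in step 8.

Step 8
Reactants: 11 rac-1-[2,2-diphenyl-7-(triisopropylsilyloxy)-1,3-benzodioxol-5-yl]prop-2-en-1-ol
Product: 12 (S)-[2,2-diphenyl-7-(triisopropylsilyloxy)-1,3-benzodioxol-5-yl][(2R)-oxiran-2-yl]methanol (erythro)
Conditions: Ti(OiPr)4 (cat.), L-(+)-DIPT, TBHP (0.6 equiv), 4 Å MS, CH2Cl2, −20 °C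
Reagents that add atoms: tert-butyl hydroperoxide, CC(C)(C)OO
Why: Sharpless kinetic resolution, in which with L-(+)-DIPT the (R)-enantiomer of 11 should be epoxidised much faster than the (S)-enantiomer and from the face that gives the erythro epoxy alcohol, so both centers of 12 (carbinol S, oxirane R) are reagent-controlled while (S)-11 stays behind and is separated.

Step 9
Reactants: 7 penta-O-benzylepicatechin-(4β→2)-phloroglucinol (1.2 equiv), 12 (S)-[2,2-diphenyl-7-(triisopropylsilyloxy)-1,3-benzodioxol-5-yl][(2R)-oxiran-2-yl]methanol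
Product: 13 5-{(R)-[2,2-diphenyl-7-(triisopropylsilyloxy)-1,3-benzodioxol-5-yl][(2R)-oxiran-2-yl]methoxy}-2-(penta-O-benzylepicatechin-4β-yl)benzene-1,3-diol
Conditions: PPh3, DIAD, THF, 0 °C → rt
Reagents that add atoms: none
Why: Mitsunobu etherification with inversion at the carbinol carbon (S to R, the future C2 of the lower unit), a coupling known for aryl oxiranyl carbinols and phloroglucinol-type phenols; of the three hydroxyls of 7 only the one para to the flavanyl group is unhindered and should react first, and the slight excess of 7 limits bis-etherification.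

Step 10
Reactants: 13 5-{(R)-[aryl][(2R)-oxiran-2-yl]methoxy}-2-(penta-O-benzylepicatechin-4β-yl)benzene-1,3-diol
Product: 14 1,3-di-O-benzyl ether of 13
Conditions: BnBr, K2CO3, DMF, rt
Reagents that add atoms: benzyl bromide, BrCc1ccccc1
Why: Williamson ether synthesis on the two remaining phenols, to which the oxirane, the TIPS ether and all stereocenters should be inert at room temperature.

Step 11
Reactants: 14 1,3-di-O-benzyl ether of 13
Product: 15 penta-O-benzylepicatechin-(4β→6)-[5,7-di-O-benzyl-4',5'-O-diphenylmethylene-3'-O-triisopropylsilyl-epigallocatechin] (lower unit 2R,3R, free 3-OH)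
Conditions: AuCl3 (5 mol %), AgOTf (15 mol %), 4 Å MS, CH2Cl2, 0 °C → rt
Reagents that add atoms: none
Why: The cationic trivalent gold Lewis acid formed from AuCl3 and AgOTf binds the oxirane oxygen, one of the two carbons ortho to the ether oxygen of the central ring attacks the terminal CH2 in an SN2-like manner to give an arenium ion, and loss of the ring proton with protonation of the metal alkoxide restores aromaticity and frees the C3 hydroxyl. The closest known reaction is the Lewis-acid-catalysed intramolecular Friedel–Crafts epoxy–arene cyclisation of 3,5-dialkoxyphenyl 1-aryl-2,3-epoxypropyl ethers to flavan-3-ols. Ring C of the lower unit closes in the 6-endo-tet mode, because the 5-exo alternative needs attack at the internal oxirane carbon, which is more hindered and inductively deactivated by the neighbouring aryloxy-bearing carbon. No stereocenter is formed or broken: C2 (R, from the Mitsunobu inversion) and C3 (R, from the epoxidation) keep their C–O bonds, so the threo ether–oxirane becomes the 2,3-cis (2R,3R) flavan-3-ol. The selectivity the step needs is the site of arene attack, and the substrate secures it: the flavanyl group sits para to the ether oxygen, the two ortho carbons are constitutionally equivalent, are the only free positions of that ring and are each activated by three oxygens, so either closure gives the 4→6 dimer and no 4→8 isomer can arise. Chemoselectivity over the acid-labile interflavan bond and benzylic ethers rests on the catalytic, aprotic conditions.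

Step 12
Reactants: 15 protected dimer with 3'-O-TIPS and free 3-OH
Product: 16 penta-O-benzylepicatechin-(4β→6)-[5,7-di-O-benzyl-4',5'-O-diphenylmethylene-epigallocatechin] (free 3-OH and 3'-OH)
Conditions: TBAF, AcOH, THF, 0 °C
Reagents that add atoms: none
Why: Fluoride-mediated desilylation of the aryl TIPS ether, buffered with acetic acid so the phenoxide is protonated at once, which should leave benzyl ethers, the ketal and the secondary alcohol untouched.

Step 13
Reactants: 16 diol (free 3-OH and 3'-OH), 17 3,4,5-tris(benzyloxy)benzoyl chloride (3 equiv)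
Product: 18 3,3'-bis-O-[3,4,5-tris(benzyloxy)benzoyl] derivative of 16
Conditions: DMAP, Et3N, CH2Cl2, 0 °C → rt
Reagents that add atoms: none
Why: DMAP-catalysed acylation with an acid chloride of the only two free hydroxyls, the secondary 3-OH and the 3'-phenol of the lower unit, which should install both galloyl esters at once while the upper 3-oxygen stays benzylated.

Step 14
Reactants: 18 fully protected dimer digallate
Product: 19 epicatechin-(4β→6)-epigallocatechin 3,3'-di-O-gallate (target)
Conditions: H2 (1 atm), Pd(OH)2/C, THF/MeOH, rt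
Reagents that add atoms: none
Why: Catalytic hydrogenolysis should cleave all thirteen benzyl ethers and the diphenylmethylene ketal under neutral conditions that should leave the two esters (without migration of the 3'-galloyl group to the neighbouring hydroxyl), the interflavan bond and every stereocenter untouched.

**Compound list**

1 | (−)-epicatechin, (2R,3R)-2-(3,4-dihydroxyphenyl)chromane-3,5,7-triol | C1c2c(O)cc(O)cc2O[C@H](c2ccc(O)c(O)c2)[C@@H]1O | starting material

2 | 5,7,3',4'-tetra-O-benzyl-(−)-epicatechin, (2R,3R)-5,7-bis(benzyloxy)-2-[3,4-bis(benzyloxy)phenyl]chroman-3-ol | C1c2c(OCc3ccccc3)cc(OCc3ccccc3)cc2O[C@H](c2ccc(OCc3ccccc3)c(OCc3ccccc3)c2)[C@@H]1O | intermediate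

3 | 3,5,7,3',4'-penta-O-benzyl-(−)-epicatechin, (2R,3R) | C1c2c(OCc3ccccc3)cc(OCc3ccccc3)cc2O[C@H](c2ccc(OCc3ccccc3)c(OCc3ccccc3)c2)[C@@H]1OCc1ccccc1 | intermediate

4 | (2R,3R,4S)-3,5,7-tris(benzyloxy)-2-[3,4-bis(benzyloxy)phenyl]-4-(2-ethoxyethoxy)chromane (4β-ether) | CCOCCO[C@H]1c2c(OCc3ccccc3)cc(OCc3ccccc3)cc2O[C@H](c2ccc(OCc3ccccc3)c(OCc3ccccc3)c2)[C@@H]1OCc1ccccc1 | intermediate

5 | phloroglucinol (benzene-1,3,5-triol) | Oc1cc(O)cc(O)c1 | starting material

6 | flavan-4-yl cation of penta-O-benzylepicatechin (C4 carbocation delocalised into ring A; 2R,3R) | [CH+]1c2c(OCc3ccccc3)cc(OCc3ccccc3)cc2O[C@H](c2ccc(OCc3ccccc3)c(OCc3ccccc3)c2)[C@@H]1OCc1ccccc1 | intermediate (not isolated)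

7 | 2-{(2R,3R,4S)-3,5,7-tris(benzyloxy)-2-[3,4-bis(benzyloxy)phenyl]chroman-4-yl}benzene-1,3,5-triol (penta-O-benzylepicatechin-(4β→2)-phloroglucinol) | Oc1cc(O)c([C@H]2c3c(OCc4ccccc4)cc(OCc4ccccc4)cc3O[C@H](c3ccc(OCc4ccccc4)c(OCc4ccccc4)c3)[C@@H]2OCc2ccccc2)c(O)c1 | intermediate

8 | 3,4,5-trihydroxybenzaldehyde | O=Cc1cc(O)c(O)c(O)c1 | starting material

9 | 7-hydroxy-2,2-diphenyl-1,3-benzodioxole-5-carbaldehyde | O=Cc1cc(O)c2OC(c3ccccc3)(c3ccccc3)Oc2c1 | intermediate

10 | 2,2-diphenyl-7-(triisopropylsilyloxy)-1,3-benzodioxole-5-carbaldehyde | O=Cc1cc(O[Si](C(C)C)(C(C)C)C(C)C)c2OC(c3ccccc3)(c3ccccc3)Oc2c1 | intermediate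

11 | rac-1-[2,2-diphenyl-7-(triisopropylsilyloxy)-1,3-benzodioxol-5-yl]prop-2-en-1-ol | C=CC(O)c1cc(O[Si](C(C)C)(C(C)C)C(C)C)c2OC(c3ccccc3)(c3ccccc3)Oc2c1 | intermediate

12 | (S)-[2,2-diphenyl-7-(triisopropylsilyloxy)-1,3-benzodioxol-5-yl][(2R)-oxiran-2-yl]methanol (erythro epoxy alcohol) | O[C@@H](c1cc(O[Si](C(C)C)(C(C)C)C(C)C)c2OC(c3ccccc3)(c3ccccc3)Oc2c1)[C@H]1CO1 | intermediate

13 | 5-{(R)-[2,2-diphenyl-7-(triisopropylsilyloxy)-1,3-benzodioxol-5-yl][(2R)-oxiran-2-yl]methoxy}-2-{(2R,3R,4S)-3,5,7-tris(benzyloxy)-2-[3,4-bis(benzyloxy)phenyl]chroman-4-yl}benzene-1,3-diol | Oc1cc(O[C@H](c2cc(O[Si](C(C)C)(C(C)C)C(C)C)c3OC(c4ccccc4)(c4ccccc4)Oc3c2)[C@H]2CO2)cc(O)c1[C@H]1c2c(OCc3ccccc3)cc(OCc3ccccc3)cc2O[C@H](c2ccc(OCc3ccccc3)c(OCc3ccccc3)c2)[C@@H]1OCc1ccccc1 | intermediate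

14 | (2R,3R,4S)-3,5,7-tris(benzyloxy)-2-[3,4-bis(benzyloxy)phenyl]-4-[2,6-bis(benzyloxy)-4-{(R)-[2,2-diphenyl-7-(triisopropylsilyloxy)-1,3-benzodioxol-5-yl][(2R)-oxiran-2-yl]methoxy}phenyl]chromane | c1ccccc1COc1cc(O[C@H](c2cc(O[Si](C(C)C)(C(C)C)C(C)C)c3OC(c4ccccc4)(c4ccccc4)Oc3c2)[C@H]2CO2)cc(OCc2ccccc2)c1[C@H]1c2c(OCc3ccccc3)cc(OCc3ccccc3)cc2O[C@H](c2ccc(OCc3ccccc3)c(OCc3ccccc3)c2)[C@@H]1OCc1ccccc1 | intermediate

15 | penta-O-benzylepicatechin-(4β→6)-[5,7-di-O-benzyl-4',5'-O-diphenylmethylene-3'-O-triisopropylsilyl-epigallocatechin]; upper 2R,3R,4R, lower 2R,3R, free lower 3-OH | CC(C)[Si](C(C)C)(C(C)C)Oc1cc([C@H]2Oc3cc(OCc4ccccc4)c([C@H]4c5c(OCc6ccccc6)cc(OCc6ccccc6)cc5O[C@H](c5ccc(OCc6ccccc6)c(OCc6ccccc6)c5)[C@@H]4OCc4ccccc4)c(OCc4ccccc4)c3C[C@H]2O)cc2OC(c3ccccc3)(c3ccccc3)Oc12 | intermediate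

16 | penta-O-benzylepicatechin-(4β→6)-[5,7-di-O-benzyl-4',5'-O-diphenylmethylene-epigallocatechin]; free lower 3-OH and 3'-OH | Oc1cc([C@H]2Oc3cc(OCc4ccccc4)c([C@H]4c5c(OCc6ccccc6)cc(OCc6ccccc6)cc5O[C@H](c5ccc(OCc6ccccc6)c(OCc6ccccc6)c5)[C@@H]4OCc4ccccc4)c(OCc4ccccc4)c3C[C@H]2O)cc2OC(c3ccccc3)(c3ccccc3)Oc12 | intermediate

17 | 3,4,5-tris(benzyloxy)benzoyl chloride | O=C(Cl)c1cc(OCc2ccccc2)c(OCc2ccccc2)c(OCc2ccccc2)c1 | starting material

18 | 3,3'-bis-O-[3,4,5-tris(benzyloxy)benzoyl] derivative of 16 (fully protected target) | O=C(Oc1cc([C@H]2Oc3cc(OCc4ccccc4)c([C@H]4c5c(OCc6ccccc6)cc(OCc6ccccc6)cc5O[C@H](c5ccc(OCc6ccccc6)c(OCc6ccccc6)c5)[C@@H]4OCc4ccccc4)c(OCc4ccccc4)c3C[C@H]2OC(=O)c2cc(OCc3ccccc3)c(OCc3ccccc3)c(OCc3ccccc3)c2)cc2OC(c3ccccc3)(c3ccccc3)Oc12)c1cc(OCc2ccccc2)c(OCc2ccccc2)c(OCc2ccccc2)c1 | intermediate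

19 | epicatechin-(4β→6)-epigallocatechin 3,3'-di-O-gallate (CNP0237700.1) | O=C(Oc1cc([C@H]2Oc3cc(O)c([C@H]4c5c(O)cc(O)cc5O[C@H](c5ccc(O)c(O)c5)[C@@H]4O)c(O)c3C[C@H]2OC(=O)c2cc(O)c(O)c(O)c2)cc(O)c1O)c1cc(O)c(O)c(O)c1 | target

**Step count**

Total: 14 steps. Longest linear sequence: 10 steps (steps 1–4 or steps 5–8, then steps 9–14).

**Steps most likely to fail**

1. Step 9. The process at risk is poor site selectivity among the three phenolic hydroxyls of 7 (ether formation at a flanking hydroxyl would lead on to the 4→8 series), together with partial loss of configuration by ionisation of the electron-rich benzylic oxyphosphonium ion. The fallback sets out from 7 and returns at 14, and fixes the site by protection instead of by rate. 7 is silylated at the unhindered para-hydroxyl (TBDPSCl, imidazole, CH2Cl2, 0 °C) to give 4-(tert-butyldiphenylsilyloxy)-2,6-dihydroxyphenyl-substituted penta-O-benzylepicatechin F1. Its two flanking phenols are benzylated (BnBr, K2CO3, DMF) to give the dibenzyl silyl ether F2. Desilylation (TBAF, AcOH, THF) gives 3,5-bis(benzyloxy)-4-(penta-O-benzylepicatechin-4β-yl)phenol F3, whose single free phenol is coupled with 12 under the Mitsunobu conditions of step 9 to give 14 directly.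

2. Step 11. The processes at risk are oxirane opening at the internal carbon (5-exo closure to a dihydrobenzofuran), hydride shift to an aldehyde, and acid-induced scission of the interflavan bond or of the benzylic aryl ether. The fallback sets out from 13 and returns at 15, and changes the nucleophile and the order of events. The ring is closed before benzylation, when the central ring is a free resorcinol-type ring and a much stronger carbon nucleophile, so the oxirane can be activated by hydrogen bonding alone (hexafluoroisopropanol, rt, no metal Lewis acid). This should give the 5,7-dihydroxy flavan-3-ol F4, the same constitution by the same equivalence of the two ortho carbons. Benzylation of its two phenols (BnBr, K2CO3, DMF; the secondary 3-OH is not alkylated by carbonate) then gives 15.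

3. Step 8. The processes at risk are a low rate ratio between the enantiomers of an electron-rich aryl vinyl carbinol and titanium-promoted opening of the benzylic epoxy alcohol. The fallback sets out from 11 and returns at 12, and lets an enzyme instead of the titanium–tartrate catalyst tell the enantiomers apart, so that no epoxide is exposed to titanium. Acylation of rac-11 with vinyl acetate and Burkholderia cepacia lipase (Amano PS, hexane/MTBE, 30 °C) should esterify the (R)-enantiomer, in which the aryl group takes the large pocket and the vinyl group the medium pocket, to give (R)-1-[2,2-diphenyl-7-(triisopropylsilyloxy)-1,3-benzodioxol-5-yl]prop-2-en-1-yl acetate F5, which is separated from unreacted (S)-11. Reductive removal of the acetyl group (iBu2AlH, CH2Cl2, −78 °C), chosen over methanolysis to spare the aryl silyl ether, gives (R)-1-arylprop-2-en-1-ol F6. Hydroxyl-directed epoxidation (VO(acac)2, TBHP, CH2Cl2, 0 °C), which favours the erythro isomer for terminal vinyl carbinols, should give 12 after removal of the minor threo isomer by chromatography.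

**Further compounds**

F1 | step 9 | 5-(tert-butyldiphenylsilyloxy)-2-{(2R,3R,4S)-3,5,7-tris(benzyloxy)-2-[3,4-bis(benzyloxy)phenyl]chroman-4-yl}benzene-1,3-diol | CC(C)(C)[Si](c1ccccc1)(c1ccccc1)Oc1cc(O)c([C@H]2c3c(OCc4ccccc4)cc(OCc4ccccc4)cc3O[C@H](c3ccc(OCc4ccccc4)c(OCc4ccccc4)c3)[C@@H]2OCc2ccccc2)c(O)c1
F2 | step 9 | 1,3-di-O-benzyl ether of F1 | CC(C)(C)[Si](c1ccccc1)(c1ccccc1)Oc1cc(OCc2ccccc2)c([C@H]2c3c(OCc4ccccc4)cc(OCc4ccccc4)cc3O[C@H](c3ccc(OCc4ccccc4)c(OCc4ccccc4)c3)[C@@H]2OCc2ccccc2)c(OCc2ccccc2)c1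
F3 | step 9 | 3,5-bis(benzyloxy)-4-{(2R,3R,4S)-3,5,7-tris(benzyloxy)-2-[3,4-bis(benzyloxy)phenyl]chroman-4-yl}phenol | Oc1cc(OCc2ccccc2)c([C@H]2c3c(OCc4ccccc4)cc(OCc4ccccc4)cc3O[C@H](c3ccc(OCc4ccccc4)c(OCc4ccccc4)c3)[C@@H]2OCc2ccccc2)c(OCc2ccccc2)c1
F4 | step 11 | penta-O-benzylepicatechin-(4β→6)-[4',5'-O-diphenylmethylene-3'-O-triisopropylsilyl-epigallocatechin] with free 3-, 5- and 7-OH on the lower unit (2R,3R) | CC(C)[Si](C(C)C)(C(C)C)Oc1cc([C@H]2Oc3cc(O)c([C@H]4c5c(OCc6ccccc6)cc(OCc6ccccc6)cc5O[C@H](c5ccc(OCc6ccccc6)c(OCc6ccccc6)c5)[C@@H]4OCc4ccccc4)c(O)c3C[C@H]2O)cc2OC(c3ccccc3)(c3ccccc3)Oc12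
F5 | step 8 | (R)-1-[2,2-diphenyl-7-(triisopropylsilyloxy)-1,3-benzodioxol-5-yl]prop-2-en-1-yl acetate | C=C[C@@H](OC(C)=O)c1cc(O[Si](C(C)C)(C(C)C)C(C)C)c2OC(c3ccccc3)(c3ccccc3)Oc2c1
F6 | step 8 | (R)-1-[2,2-diphenyl-7-(triisopropylsilyloxy)-1,3-benzodioxol-5-yl]prop-2-en-1-ol | C=C[C@@H](O)c1cc(O[Si](C(C)C)(C(C)C)C(C)C)c2OC(c3ccccc3)(c3ccccc3)Oc2c1
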